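**Retrosynthetic overview**

- The strategy rests on ring C: C4 is a single carbonyl carbon bridging C4a of ring A and the C3=C2 unit that carries ring B, and O1 on the neighbouring C8a can close onto C2. Ring C is therefore cut into a ring A ortho-iodophenol, carbon monoxide and a ring B arylacetylene, forming C4a–C4, C4–C3 and O1–C2 in one palladium-catalysed operation.
- After the annulation, the 3-hydroxyl is installed by C3 lithiation, borylation and oxidation, and the four MOM ethers are then removed.
- The iodophenol comes from iodination of mirror-symmetric 3,5-bis(methoxymethoxy)-4-prenylphenol, whose two ortho positions are equivalent, so the prenyl group can only end at C6. This phenol is made from phloroglucinol by bis-MOM protection, TIPS capping, and directed lithiation and prenylation between the two MOM ethers.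
- The alkyne comes from 2,4-dihydroxybenzaldehyde by MOM protection and Ohira–Bestmann homologation.
- Ring order: rings A and B are bought as arenes; ring C is the only ring formed (step 8).

Key step: step 8

Remark: the target has no stereocentre and no stereogenic double bond, so no step needs stereocontrol.

**Route**

Step 1
Reactants: 1 phloroglucinol
Product: 2 3,5-bis(methoxymethoxy)phenol
Conditions: MOMCl (2.0 equiv), i-Pr2NEt, CH2Cl2–DMF, 0 °C to rt; chromatography
Reagents that add atoms: chloromethyl methyl ether (MOMCl), COCCl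
Why: Williamson-type O-alkylation with an α-chloro ether on three equivalent hydroxyls is a statistical protection, so control of stoichiometry should make the bis-ether the main product, separable from the mono- and tris-ethers by chromatography.

Step 2
Reactants: 2 3,5-bis(methoxymethoxy)phenol
Product: 3 [3,5-bis(methoxymethoxy)phenoxy]tri(propan-2-yl)silane
Conditions: TIPSCl, imidazole, DMF, rt
Reagents that add atoms: triisopropylsilyl chloride (TIPSCl), CC(C)[Si](Cl)(C(C)C)C(C)C
Why: Imidazole-mediated silylation of the remaining phenol installs a bulky, poorly coordinating silyl ether that shields its own ortho positions and survives alkyllithium, leaving the C–H between the two MOM ethers as the only lithiation site.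

Step 3
Reactants: 3 [3,5-bis(methoxymethoxy)phenoxy]tri(propan-2-yl)silane; 4 prenyl bromide (1-bromo-3-methylbut-2-ene)
Product: 6 [3,5-bis(methoxymethoxy)-4-(3-methylbut-2-enyl)phenoxy]tri(propan-2-yl)silane, via aryllithium 5 (not isolated)
Conditions: n-BuLi, THF, 0 °C; then CuI (10 mol %), 4, −78 °C to rt
Reagents that add atoms: prenyl bromide (4), CC(C)=CCBr
Why: Directed ortho-metalation removes the C–H doubly activated by the two flanking MOM ethers, and copper-catalysed alkylation of the aryllithium at the primary carbon of prenyl bromide (SN2 mode) should give the symmetric prenyl arene.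

Step 4
Reactants: 6 [3,5-bis(methoxymethoxy)-4-(3-methylbut-2-enyl)phenoxy]tri(propan-2-yl)silane
Product: 7 3,5-bis(methoxymethoxy)-4-(3-methylbut-2-enyl)phenol
Conditions: Bu4NF, AcOH, THF, 0 °C
Reagents that add atoms: none
Why: Fluoride-mediated desilylation cleaves the aryl silyl ether readily, and the acetic acid buffer keeps the medium near neutral so the MOM ethers and the alkene should be untouched.

Step 5
Reactants: 7 3,5-bis(methoxymethoxy)-4-(3-methylbut-2-enyl)phenol
Product: 8 2-iodo-3,5-bis(methoxymethoxy)-4-(3-methylbut-2-enyl)phenol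
Conditions: NIS (1.0 equiv), CH2Cl2, −20 to 0 °C, dark
Reagents that add atoms: N-iodosuccinimide (NIS), O=C1CCC(=O)N1I
Why: Electrophilic aromatic iodination of a phloroglucinol-type phenol whose para position is blocked and whose two ortho positions are equivalent can give only one mono-iodide, and the highly activated ring should react faster than the trisubstituted alkene when one equivalent is used cold.

Step 6
Reactants: 9 2,4-dihydroxybenzaldehyde
Product: 10 2,4-bis(methoxymethoxy)benzaldehyde
Conditions: MOMCl (3 equiv), i-Pr2NEt, DMF, 0 °C to rt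
Reagents that add atoms: chloromethyl methyl ether (MOMCl), COCCl
Why: Williamson-type MOM protection of both phenols, with excess reagent to drive the hydrogen-bonded 2-hydroxyl to completion.

Step 7
Reactants: 10 2,4-bis(methoxymethoxy)benzaldehyde
Product: 11 1-ethynyl-2,4-bis(methoxymethoxy)benzene
Conditions: dimethyl (1-diazo-2-oxopropyl)phosphonate, K2CO3, MeOH, 0 °C to rt
Reagents that add atoms: dimethyl (1-diazo-2-oxopropyl)phosphonate (Ohira–Bestmann reagent), CC(=O)C(=[N+]=[N-])P(=O)(OC)OC
Why: Seyferth–Gilbert homologation in the Ohira–Bestmann variant (methanolysis to the diazomethylphosphonate anion, olefination, loss of N2 and 1,2-hydrogen shift) converts the aldehyde into the terminal alkyne under mild base that leaves the MOM ethers intact.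

Step 8
Reactants: 8 2-iodo-3,5-bis(methoxymethoxy)-4-(3-methylbut-2-enyl)phenol; 11 1-ethynyl-2,4-bis(methoxymethoxy)benzene; 12 carbon monoxide
Product: 15 5,7-bis(methoxymethoxy)-2-[2,4-bis(methoxymethoxy)phenyl]-6-(3-methylbut-2-enyl)chromen-4-one, via ynone 13 (not isolated), via enaminone 14 (not isolated)
Conditions: PdCl2(dppf) (5 mol %), CO (10–20 atm), Et2NH, 100–120 °C, no copper
Reagents that add atoms: carbon monoxide (12), [C-]#[O+]; diethylamine, CCNCC (held only in intermediate 14)
Why: Oxidative addition of the C–I bond of 8 to zerovalent palladium (formed in situ from PdCl2(dppf) and the amine), CO insertion to the aroyl complex of divalent palladium, and amine-assisted coupling with alkyne 11 followed by reductive elimination give ynone 13, forming C4a–C4 and C4–C3. Diethylamine then adds to the β-carbon of the ynone to give enaminone 14, whose phenolic oxygen attacks that same carbon (the future C2) and expels the amine, forming O1–C2 and closing ring C. The closest known reaction type is the carbonylative Sonogashira coupling of ortho-iodophenols with terminal arylacetylenes with in situ cyclization to flavones. Ring C closes in a 6-endo mode by addition–elimination at the β-carbon of the vinylogous amide, and no stereocentre is created. The step needs carbonylative over direct coupling (which would lead to a 2-arylbenzofuran) and 6-endo over 5-exo closure (aurone); the first is secured by CO pressure, the absence of copper and the fast CO insertion of an electron-rich, di-ortho-substituted arylpalladium, the second by the secondary amine, which makes the β-carbon the only electrophilic site. Regiochemistry on ring A is fixed because 8 carries a single free hydroxyl, so the prenyl group can only end at C6, and the basic, non-oxidizing medium spares the alkene and the MOM ethers.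

Step 9
Reactants: 15 5,7-bis(methoxymethoxy)-2-[2,4-bis(methoxymethoxy)phenyl]-6-(3-methylbut-2-enyl)chromen-4-one
Product: 18 3-hydroxy-5,7-bis(methoxymethoxy)-2-[2,4-bis(methoxymethoxy)phenyl]-6-(3-methylbut-2-enyl)chromen-4-one, via 3-lithioflavone 16 (not isolated), via lithium trimethoxyborate 17 (not isolated)
Conditions: LiN(i-Pr)2 (LDA), THF, −78 °C; B(OMe)3, −78 to 0 °C; then AcOH, 30% aq. H2O2, 0 °C to rt
Reagents that add atoms: hydrogen peroxide, OO; trimethyl borate, COB(OC)OC (held only in intermediate 17)
Why: The vinylic C3–H next to the carbonyl is the most acidic proton of a 5-alkoxyflavone and is removed by LDA at −78 °C (known C3 lithiation of flavones), and borate trapping followed by peroxide oxidation of the C–B bond gives the 3-hydroxyl, while the amide base at low temperature should not lithiate the MOM-flanked aryl positions and buffered peroxide at 0 °C should spare the prenyl alkene.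

Step 10
Reactants: 18 3-hydroxy-5,7-bis(methoxymethoxy)-2-[2,4-bis(methoxymethoxy)phenyl]-6-(3-methylbut-2-enyl)chromen-4-one
Product: 19 3,5,7-trihydroxy-2-(2,4-dihydroxyphenyl)-6-(3-methylbut-2-enyl)chromen-4-one (CNP0154752.0)
Conditions: aq. HCl (3 M), MeOH, 40 °C, monitored and stopped at full conversion
Reagents that add atoms: none
Why: Acid-catalysed acetal methanolysis transfers the four methoxymethyl groups to methanol as dimethoxymethane, and dilute acid at moderate temperature is chosen so that acetal cleavage should outrun protonation of the prenyl alkene.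

**Compound list**

1 | phloroglucinol (benzene-1,3,5-triol) | Oc1cc(O)cc(O)c1 | starting material
2 | 3,5-bis(methoxymethoxy)phenol | COCOc1cc(O)cc(OCOC)c1 | intermediate
3 | [3,5-bis(methoxymethoxy)phenoxy]tri(propan-2-yl)silane | COCOc1cc(OCOC)cc(O[Si](C(C)C)(C(C)C)C(C)C)c1 | intermediate
4 | prenyl bromide (1-bromo-3-methylbut-2-ene) | CC(C)=CCBr | starting material
5 | [2,6-bis(methoxymethoxy)-4-(triisopropylsilyloxy)phenyl]lithium | [Li]c1c(OCOC)cc(O[Si](C(C)C)(C(C)C)C(C)C)cc1OCOC | intermediate (not isolated)
6 | [3,5-bis(methoxymethoxy)-4-(3-methylbut-2-enyl)phenoxy]tri(propan-2-yl)silane | CC(C)=CCc1c(OCOC)cc(O[Si](C(C)C)(C(C)C)C(C)C)cc1OCOC | intermediate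
7 | 3,5-bis(methoxymethoxy)-4-(3-methylbut-2-enyl)phenol | CC(C)=CCc1c(OCOC)cc(O)cc1OCOC | intermediate
8 | 2-iodo-3,5-bis(methoxymethoxy)-4-(3-methylbut-2-enyl)phenol | CC(C)=CCc1c(OCOC)cc(O)c(I)c1OCOC | intermediate
9 | 2,4-dihydroxybenzaldehyde | O=Cc1ccc(O)cc1O | starting material
10 | 2,4-bis(methoxymethoxy)benzaldehyde | O=Cc1ccc(OCOC)cc1OCOC | intermediate
11 | 1-ethynyl-2,4-bis(methoxymethoxy)benzene | C#Cc1ccc(OCOC)cc1OCOC | intermediate
12 | carbon monoxide | [C-]#[O+] | starting material
13 | 1-[6-hydroxy-2,4-bis(methoxymethoxy)-3-(3-methylbut-2-enyl)phenyl]-3-[2,4-bis(methoxymethoxy)phenyl]prop-2-yn-1-one | CC(C)=CCc1c(OCOC)cc(O)c(C(=O)C#Cc2ccc(OCOC)cc2OCOC)c1OCOC | intermediate (not isolated)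
14 | 3-(diethylamino)-1-[6-hydroxy-2,4-bis(methoxymethoxy)-3-(3-methylbut-2-enyl)phenyl]-3-[2,4-bis(methoxymethoxy)phenyl]prop-2-en-1-one (alkene geometry not defined; both isomers converge) | CC(C)=CCc1c(OCOC)cc(O)c(C(=O)C=C(N(CC)CC)c2ccc(OCOC)cc2OCOC)c1OCOC | intermediate (not isolated)
15 | 5,7-bis(methoxymethoxy)-2-[2,4-bis(methoxymethoxy)phenyl]-6-(3-methylbut-2-enyl)chromen-4-one | CC(C)=CCc1c(OCOC)cc2oc(-c3ccc(OCOC)cc3OCOC)cc(=O)c2c1OCOC | intermediate
16 | {5,7-bis(methoxymethoxy)-2-[2,4-bis(methoxymethoxy)phenyl]-6-(3-methylbut-2-enyl)-4-oxochromen-3-yl}lithium | CC(C)=CCc1c(OCOC)cc2oc(-c3ccc(OCOC)cc3OCOC)c([Li])c(=O)c2c1OCOC | intermediate (not isolated)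
17 | lithium {5,7-bis(methoxymethoxy)-2-[2,4-bis(methoxymethoxy)phenyl]-6-(3-methylbut-2-enyl)-4-oxochromen-3-yl}trimethoxyborate | [Li+].CO[B-](OC)(OC)c1c(-c2ccc(OCOC)cc2OCOC)oc2cc(OCOC)c(CC=C(C)C)c(OCOC)c2c1=O | intermediate (not isolated)
18 | 3-hydroxy-5,7-bis(methoxymethoxy)-2-[2,4-bis(methoxymethoxy)phenyl]-6-(3-methylbut-2-enyl)chromen-4-one | CC(C)=CCc1c(OCOC)cc2oc(-c3ccc(OCOC)cc3OCOC)c(O)c(=O)c2c1OCOC | intermediate
19 | 3,5,7-trihydroxy-2-(2,4-dihydroxyphenyl)-6-(3-methylbut-2-enyl)chromen-4-one (CNP0154752.0) | CC(C)=CCc1c(O)cc2oc(-c3ccc(O)cc3O)c(O)c(=O)c2c1O | target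

**Step count**

Total steps: 10. Longest linear sequence: 8 steps (steps 1, 2, 3, 4, 5, 8, 9, 10).

**Steps most likely to fail**

1. Step 8. Direct, non-carbonylative coupling may outpace CO insertion (leading towards a 2-arylbenzofuran), or oxidative addition into the hindered, electron-rich C–I bond may be slow enough for hydrodeiodination to compete. The fallback builds the same ynone without palladium; it sets out from 11 and 8 and rejoins the route at 13 and then 15. Alkyne 11 is deprotonated (n-BuLi, THF, −78 °C) to lithium [2,4-bis(methoxymethoxy)phenyl]acetylide F1 and formylated with DMF (KH2PO4 quench) to 3-[2,4-bis(methoxymethoxy)phenyl]prop-2-ynal F2. Iodophenol 8 is treated with n-BuLi (2.1 equiv, THF, −78 °C; O–H deprotonation, then iodine–lithium exchange) to give lithium 2-lithio-3,5-bis(methoxymethoxy)-4-(3-methylbut-2-enyl)phenoxide F3. Addition of F3 to F2 should give racemic 1-[6-hydroxy-2,4-bis(methoxymethoxy)-3-(3-methylbut-2-enyl)phenyl]-3-[2,4-bis(methoxymethoxy)phenyl]prop-2-yn-1-ol F4. MnO2 (CH2Cl2, rt) oxidizes the benzylic, propargylic alcohol to ynone 13, and Et2NH in EtOH at 60 °C closes it through enaminone 14 to flavone 15.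

2. Step 9. Deprotonation may occur at the wrong site (C8, or C3′ between the two MOM ethers of ring B), the amide may add to C2, or the peroxide work-up may oxidize the prenyl alkene. The fallback avoids strong base by conjugate addition and α-oxidation; it sets out from 15 and rejoins the route at target 19. Flavone 15 is treated with PhI(OAc)2 and KOH in MeOH (0 °C to rt): methoxide adds at C2 and the resulting enolate is oxidized at C3. This should give racemic 3-hydroxy-2,4,4-trimethoxy-5,7-bis(methoxymethoxy)-2-[2,4-bis(methoxymethoxy)phenyl]-6-(3-methylbut-2-enyl)chromane F5, whose two stereocentres are destroyed in the next operation. Aqueous HCl in MeOH then hydrolyses the ketal, eliminates methanol across C2–C3 and cleaves the four MOM ethers in the same operation to give 19.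

3. Step 10. The liberated 5- or 7-hydroxyl may add to the protonated prenyl alkene (closure to a dimethylchroman ring) in competition with acetal cleavage. The fallback avoids protic acid; it sets out from 18 and rejoins the route at 19. Treatment of 18 with TMSOTf and 2,2′-bipyridyl (MeCN, 0 °C to rt) should convert the aryl MOM ethers and the free 3-hydroxyl into silyl ethers, giving 3,5,7-tris(trimethylsilyloxy)-2-[2,4-bis(trimethylsilyloxy)phenyl]-6-(3-methylbut-2-enyl)chromen-4-one F6. Addition of water at neutral pH hydrolyses the aryl silyl ethers to 19.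

**Further compounds**

F1 | step 8 | lithium [2,4-bis(methoxymethoxy)phenyl]acetylide | [Li]C#Cc1ccc(OCOC)cc1OCOC
F2 | step 8 | 3-[2,4-bis(methoxymethoxy)phenyl]prop-2-ynal | O=CC#Cc1ccc(OCOC)cc1OCOC
F3 | step 8 | lithium 2-lithio-3,5-bis(methoxymethoxy)-4-(3-methylbut-2-enyl)phenoxide | [Li]Oc1cc(OCOC)c(CC=C(C)C)c(OCOC)c1[Li]
F4 | step 8 | 1-[6-hydroxy-2,4-bis(methoxymethoxy)-3-(3-methylbut-2-enyl)phenyl]-3-[2,4-bis(methoxymethoxy)phenyl]prop-2-yn-1-ol (racemic) | CC(C)=CCc1c(OCOC)cc(O)c(C(O)C#Cc2ccc(OCOC)cc2OCOC)c1OCOC
F5 | step 9 | 3-hydroxy-2,4,4-trimethoxy-5,7-bis(methoxymethoxy)-2-[2,4-bis(methoxymethoxy)phenyl]-6-(3-methylbut-2-enyl)chromane (racemic, relative configuration not defined) | CC(C)=CCc1c(OCOC)cc2OC(OC)(c3ccc(OCOC)cc3OCOC)C(O)C(OC)(OC)c2c1OCOC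
F6 | step 10 | 3,5,7-tris(trimethylsilyloxy)-2-[2,4-bis(trimethylsilyloxy)phenyl]-6-(3-methylbut-2-enyl)chromen-4-one | CC(C)=CCc1c(O[Si](C)(C)C)cc2oc(-c3ccc(O[Si](C)(C)C)cc3O[Si](C)(C)C)c(O[Si](C)(C)C)c(=O)c2c1O[Si](C)(C)C
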